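**Retrosynthetic overview**
1. Last bond: C3 of a bought 3-bromobutenolide is joined to the end of an allyl arm by hydroboration and B-alkyl Suzuki coupling. The butenolide ring is never built; it arrives intact.
2. That allyl arm and the free CH2OH on the S centre are released together by zinc from a 2-(bromomethyl)tetrahydrofuran, which masks both through the middle of the route.
3. The Z-allylic alcohol arm comes from a vinyl group on the R centre and (Z)-3-iodo-2-methylprop-2-en-1-ol (a second B-alkyl Suzuki coupling).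
4. The R centre and its acetate come from an enantioselective copper-catalysed SN2' coupling of the alkylborane from the free allyl arm with (Z)-4-chlorobut-2-enyl acetate.
5. Key step and only ring formation: an enantioselective, C–O bond-forming bromoetherification picks one of the two enantiotopic allyl groups of achiral 2-allylpent-4-en-1-ol. The tetrahydrofuran is made in step 2 and opened in step 7.

Assumption: 2-allylpent-4-enoic acid, (Z)-1,4-dichlorobut-2-ene, prop-2-yn-1-ol and 3-bromofuran-2(5H)-one are bought. The ligand antipodes named are assigned by analogy and would be swapped if the opposite sense were found.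

**Step 1**
Reactants: 1 2-allylpent-4-enoic acid
Product: 2 2-allylpent-4-en-1-ol
Conditions: LiAlH4 (1.2 equiv), Et2O, 0 °C to reflux, 2 h; H2O/NaOH work-up
Reagents that add atoms: none
Why: Hydride reduction of a carboxylic acid with LiAlH4 leaves isolated terminal alkenes alone and gives the achiral alcohol whose branching carbon carries two enantiotopic allyl groups.

**Step 2**
Reactants: 2 2-allylpent-4-en-1-ol
Product: 3 (2S,4S)-4-allyl-2-(bromomethyl)tetrahydrofuran
Conditions: Cu(OTf)2 (15 mol %), (S,S)-tBu-box (18 mol %), 2,2-dibromopropane (6 equiv), MnO2 (3 equiv), K2CO3 (1 equiv), 4 Å MS, PhCF3, 105 °C, sealed tube, 24 h; cis isomer separated from trans on silica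
Reagents that add atoms: 2,2-dibromopropane, CC(C)(Br)Br
Why: Proposed new method: the box-ligated divalent copper alkoxide of 2 adds O and Cu syn across one allyl group through a chair-like transition state, so C–O bond formation is the stereo-determining event (the ligand fixes the alkene face and hence 2S, and only the pro-S allyl group can offer that face while the spectator allyl sits pseudo-equatorial, which gives the cis ring and 4S), after which the weak C–Cu bond homolyses, the primary radical takes bromine from the concentrated 2,2-dibromopropane before it can reach the second alkene, and MnO2 returns monovalent copper to divalent copper; the closest known reaction type is the copper/bis(oxazoline)-catalysed enantioselective oxycupration of 4-pentenols (carboetherification, hydroalkoxylation) together with the halogen-atom-transfer aminohalogenation of pentenyl sulfonamides, but to my knowledge neither a bromine-atom-transfer ending in the oxygen series nor a choice between two enantiotopic allyl groups has been shown.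

**Step 3**
Reactants: 4 (Z)-1,4-dichlorobut-2-ene
Product: 5 (Z)-4-chlorobut-2-en-1-yl acetate
Conditions: KOAc (0.8 equiv), Bu4NCl (5 mol %), MeCN, 50 °C; fractional distillation
Reagents that add atoms: potassium acetate, CC(=O)[O-].[K+]
Why: SN2 displacement of one primary allylic chloride by acetate keeps the Z geometry, and sub-stoichiometric acetate plus distillation removes unreacted dichloride and the diacetate.

**Step 4**
Reactants: 3 (2S,4S)-4-allyl-2-(bromomethyl)tetrahydrofuran; 5 (Z)-4-chlorobut-2-en-1-yl acetate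
Product: 7 (2R)-2-{3-[(3S,5S)-5-(bromomethyl)tetrahydrofuran-3-yl]propyl}but-3-en-1-yl acetate, via B-alkyl-9-BBN adduct 6 (not isolated)
Conditions: 3, (9-BBN-H)2 (0.55 equiv), THF, 60 °C, 1 h; KOEt (1.0 equiv); then (CuOTf)2·toluene (5 mol %), (R)-DTBM-SEGPHOS (11 mol %), 5 (1.3 equiv), THF–dioxane, 15 °C, 24 h
Reagents that add atoms: 9-borabicyclo[3.3.1]nonane (9-BBN-H), [H]B1C2CCCC1CCC2 (its boron unit stays in 6 only; 7 keeps just the hydrogen)
Why: Anti-Markovnikov hydroboration of the only alkene is followed by the known copper/chiral bisphosphine-catalysed γ-selective (SN2') allyl–alkyl coupling of an alkyl-9-BBN ate complex, in which the alkylcopper attacks the alkene carbon bearing CH2OAc as chloride leaves, the ligand alone sets the new centre as R because the ring centres are remote, and acetate and alkyl bromide survive because the ethoxide is bound in the borate before 5 is added.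

**Step 5**
Reactants: 8 prop-2-yn-1-ol
Product: 10 (Z)-3-iodo-2-methylprop-2-en-1-ol, via alkenylmagnesium alkoxide 9 (not isolated)
Conditions: MeMgBr (2.5 equiv), CuI (10 mol %), THF, −10 °C to rt, 12 h; I2 (1.2 equiv), −10 °C; cold 1 M HCl
Reagents that add atoms: methylmagnesium bromide, C[Mg]Br; iodine, [I][I]
Why: Copper-catalysed anti-carbomagnesiation of the propargylic alkoxide puts methyl on C2 and magnesium on C3 cis to CH2O (five-membered chelate), and iodinolysis with retention gives the Z iodide.

**Step 6**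
Reactants: 7 (2R)-2-{3-[(3S,5S)-5-(bromomethyl)tetrahydrofuran-3-yl]propyl}but-3-en-1-yl acetate; 10 (Z)-3-iodo-2-methylprop-2-en-1-ol
Product: 12 (2R,5Z)-2-{3-[(3S,5S)-5-(bromomethyl)tetrahydrofuran-3-yl]propyl}-7-hydroxy-6-methylhept-5-en-1-yl acetate, via B-alkyl-9-BBN adduct 11 (not isolated)
Conditions: 7, 9-BBN-H (1.3 equiv), THF, rt, 4 h; then 10 (1.2 equiv), Pd(dppf)Cl2 (5 mol %), AsPh3 (10 mol %), K3PO4 (3 M aq, 2.5 equiv), DMF, rt, 12 h
Reagents that add atoms: 9-borabicyclo[3.3.1]nonane (9-BBN-H), [H]B1C2CCCC1CCC2 (its boron unit stays in 11 only; 12 keeps just the hydrogen)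
Why: In this B-alkyl Suzuki–Miyaura coupling 9-BBN adds to the terminal carbon of the vinyl group, the alkenyl iodide undergoes oxidative addition far faster than the β-oxygenated primary bromide, the Z geometry is retained and no stereocentre is touched.

**Step 7**
Reactants: 12 (2R,5Z)-2-{3-[(3S,5S)-5-(bromomethyl)tetrahydrofuran-3-yl]propyl}-7-hydroxy-6-methylhept-5-en-1-yl acetate
Product: 13 (2R,5Z)-7-hydroxy-2-[(4S)-4-(hydroxymethyl)hept-6-en-1-yl]-6-methylhept-5-en-1-yl acetate
Conditions: Zn dust (acid-washed, 15 equiv), NH4Cl (5 equiv), EtOH–H2O 9:1, 80 °C, 3 h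
Reagents that add atoms: none
Why: In this Boord-type reductive fragmentation zinc inserts into the C–Br bond and expels the β-alkoxide, which gives back the terminal alkene and the primary alcohol at once, erases the helper ring centre and leaves the S centre, the acetate and the Z-allylic alcohol untouched.

**Step 8**
Reactants: 13 (2R,5Z)-7-hydroxy-2-[(4S)-4-(hydroxymethyl)hept-6-en-1-yl]-6-methylhept-5-en-1-yl acetate; 14 3-bromofuran-2(5H)-one
Product: 16 (2R,5Z)-7-hydroxy-2-[(4S)-4-(hydroxymethyl)-7-(2-oxo-2,5-dihydrofuran-3-yl)heptyl]-6-methylhept-5-en-1-yl acetate, via tris-9-BBN adduct 15 (not isolated)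
Conditions: 13, 9-BBN-H (3.3 equiv), THF, 0 °C to rt, 3 h; then 14 (1.5 equiv), Pd(dppf)Cl2 (10 mol %), AsPh3 (20 mol %), K3PO4 (3 M aq, 3 equiv), DMF, rt, 8 h
Reagents that add atoms: 9-borabicyclo[3.3.1]nonane (9-BBN-H), [H]B1C2CCCC1CCC2 (its boron units stay in 15 only; 16 keeps just the hydrogen)
Why: In this B-alkyl Suzuki–Miyaura coupling of an α-bromo-enoate-type halide two equivalents of 9-BBN are spent on the hydroxyls (borinates, hydrolysed by the aqueous base), the third adds to the terminal alkene much faster than to the trisubstituted one, phosphate at room temperature spares acetate and butenolide, and no stereocentre is touched.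

**Compound list**
1 | 2-allylpent-4-enoic acid (diallylacetic acid) | C=CCC(CC=C)C(=O)O | starting material
2 | 2-allylpent-4-en-1-ol | C=CCC(CC=C)CO | intermediate
3 | (2S,4S)-4-allyl-2-(bromomethyl)tetrahydrofuran (cis) | C=CC[C@@H]1CO[C@H](CBr)C1 | intermediate
4 | (Z)-1,4-dichlorobut-2-ene | ClC/C=C\CCl | starting material
5 | (Z)-4-chlorobut-2-en-1-yl acetate | CC(=O)OC/C=C\CCl | intermediate
6 | 9-{3-[(3S,5S)-5-(bromomethyl)tetrahydrofuran-3-yl]propyl}-9-borabicyclo[3.3.1]nonane | B1(CCC[C@@H]2CO[C@H](CBr)C2)C3CCCC1CCC3 | intermediate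
7 | (2R)-2-{3-[(3S,5S)-5-(bromomethyl)tetrahydrofuran-3-yl]propyl}but-3-en-1-yl acetate | CC(=O)OC[C@@H](C=C)CCC[C@@H]1CO[C@H](CBr)C1 | intermediate
8 | prop-2-yn-1-ol | C#CCO | starting material
9 | bromomagnesium (Z)-3-(bromomagnesio)-2-methylprop-2-en-1-olate (Mg on carbon cis to CH2O) | Br[Mg]/C=C(/C)CO[Mg]Br | intermediate
10 | (Z)-3-iodo-2-methylprop-2-en-1-ol | I/C=C(/C)CO | intermediate
11 | 9-BBN adduct of 7 (boron on the former vinyl terminus, all three stereocentres placed as in 7) | CC(=O)OC[C@@H](CCB1C2CCCC1CCC2)CCC[C@@H]3CO[C@H](CBr)C3 | intermediate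
12 | (2R,5Z)-2-{3-[(3S,5S)-5-(bromomethyl)tetrahydrofuran-3-yl]propyl}-7-hydroxy-6-methylhept-5-en-1-yl acetate | CC(=O)OC[C@@H](CC/C=C(/C)CO)CCC[C@@H]1CO[C@H](CBr)C1 | intermediate
13 | (2R,5Z)-7-hydroxy-2-[(4S)-4-(hydroxymethyl)hept-6-en-1-yl]-6-methylhept-5-en-1-yl acetate | CC(=O)OC[C@@H](CC/C=C(/C)CO)CCC[C@H](CO)CC=C | intermediate
14 | 3-bromofuran-2(5H)-one | O=C1OCC=C1Br | starting material
15 | tris(9-BBN) adduct of 13 (boron on the former alkene terminus, both hydroxyls as O-(9-BBN) borinates, stereocentres placed as in 13) | CC(=O)OC[C@@H](CC/C=C(/C)COB1C2CCCC1CCC2)CCC[C@H](COB3C4CCCC3CCC4)CCCB5C6CCCC5CCC6 | intermediate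
16 | (2R,5Z)-7-hydroxy-2-[(4S)-4-(hydroxymethyl)-7-(2-oxo-2,5-dihydrofuran-3-yl)heptyl]-6-methylhept-5-en-1-yl acetate | CC(=O)OC[C@@H](CC/C=C(/C)CO)CCC[C@H](CO)CCCC1=CCOC1=O | target

**Step count**
Total steps: 8. Longest linear sequence: 6 (steps 1, 2, 4, 6, 7, 8).

**Three steps most likely to fail**

*Step 2 (the new reaction).*
- Risks: the backbone has only one substituent, so ring closure may be slow.
- The minor trans isomer carries the opposite C4 configuration, so the cis/trans ratio limits the yield and the isomers must be separated cleanly.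
- The spectator allyl group may be attacked by radicals.
- Fallback (known chemistry, from 2 back to 3): NBS (1.05 equiv) in CH2Cl2 at 0 °C closes the ring by ordinary, unselective bromoetherification. It gives 3 together with its mirror image (2R,4R)-4-allyl-2-(bromomethyl)tetrahydrofuran F1 and the two trans isomers (2R,4S)-4-allyl-2-(bromomethyl)tetrahydrofuran F2 and (2S,4R)-4-allyl-2-(bromomethyl)tetrahydrofuran F3. Silica gel removes F2 and F3. Preparative chromatography of the cis racemate on a chiral polysaccharide phase then separates 3 from F1.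

*Step 4.*
- Risks: the allylic chloride carries a second, weaker leaving group (acetate) and an ester that free ethoxide could cleave.
- The enantioselectivity has not been proven for a CH2OAc substituent.
- Fallback (from 6 back to 7; a C–O bond again sets the centre):
  - Borane 6 is cross-coupled (Pd(dppf)Cl2, K3PO4 aq, DMF, rt) with 2-bromoprop-2-en-1-ol to give 5-[(3S,5S)-5-(bromomethyl)tetrahydrofuran-3-yl]-2-methylenepentan-1-ol F4.
  - 9-BBN-H (2.2 equiv) gives the bis(9-BBN) adduct of that allylic alcohol F5, and NaBO3 oxidises it to 2-{3-[(3S,5S)-5-(bromomethyl)tetrahydrofuran-3-yl]propyl}propane-1,3-diol F6.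
  - Pseudomonas cepacia lipase and vinyl acetate in iPr2O acetylate one diastereotopic hydroxymethyl group to give (2R)-5-[(3S,5S)-5-(bromomethyl)tetrahydrofuran-3-yl]-2-(hydroxymethyl)pentyl acetate F7.
  - Dess–Martin periodinane gives (2S)-5-[(3S,5S)-5-(bromomethyl)tetrahydrofuran-3-yl]-2-formylpentyl acetate F8.
  - Salt-free Ph3P=CH2 in THF at −78 °C converts the formyl group into the vinyl group of 7.

*Step 8.*
- Risks: the bromobutenolide is base-sensitive, and the borane may protodeboronate before a slow coupling.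
- Fallback (from 13 back to 16; the ring is built instead of bought): a ruthenium-catalysed Alder-ene reaction of the allyl group of 13 with ethyl 4-hydroxybut-2-ynoate ([CpRu(MeCN)3]PF6, 5 mol %, acetone, rt) gives ethyl (Z)-4-hydroxy-2-[(2E,4S)-alk-2-enyl]but-2-enoate F9. This closes in the flask to the butenolide with an E double bond next to the S centre, (2R,5Z)-7-hydroxy-2-[(4S,5E)-4-(hydroxymethyl)-7-(2-oxo-2,5-dihydrofuran-3-yl)hept-5-en-1-yl]-6-methylhept-5-en-1-yl acetate F10. RhCl(PPh3)3 under H2 (1 atm, benzene–EtOH) then saturates only the disubstituted alkene and gives 16.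

**Further compounds**
F1 | step 2 | (2R,4R)-4-allyl-2-(bromomethyl)tetrahydrofuran | C=CC[C@H]1CO[C@@H](CBr)C1
F2 | step 2 | (2R,4S)-4-allyl-2-(bromomethyl)tetrahydrofuran | C=CC[C@@H]1CO[C@@H](CBr)C1
F3 | step 2 | (2S,4R)-4-allyl-2-(bromomethyl)tetrahydrofuran | C=CC[C@H]1CO[C@H](CBr)C1
F4 | step 4 | 5-[(3S,5S)-5-(bromomethyl)tetrahydrofuran-3-yl]-2-methylenepentan-1-ol | C=C(CO)CCC[C@@H]1CO[C@H](CBr)C1
F5 | step 4 | bis(9-BBN) adduct of F4 (boron on the former methylene carbon and on oxygen, new centre unassigned) | C(B1C2CCCC1CCC2)C(COB3C4CCCC3CCC4)CCC[C@@H]5CO[C@H](CBr)C5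
F6 | step 4 | 2-{3-[(3S,5S)-5-(bromomethyl)tetrahydrofuran-3-yl]propyl}propane-1,3-diol | OCC(CO)CCC[C@@H]1CO[C@H](CBr)C1
F7 | step 4 | (2R)-5-[(3S,5S)-5-(bromomethyl)tetrahydrofuran-3-yl]-2-(hydroxymethyl)pentyl acetate | CC(=O)OC[C@@H](CO)CCC[C@@H]1CO[C@H](CBr)C1
F8 | step 4 | (2S)-5-[(3S,5S)-5-(bromomethyl)tetrahydrofuran-3-yl]-2-formylpentyl acetate | CC(=O)OC[C@@H](C=O)CCC[C@@H]1CO[C@H](CBr)C1
F9 | step 8 | ethyl (Z)-4-hydroxy-2-[(2E,4S)-alk-2-enyl]but-2-enoate, the open Alder-ene adduct of 13 | CC(=O)OC[C@@H](CC/C=C(/C)CO)CCC[C@H](CO)/C=C/C/C(C(=O)OCC)=C/CO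
F10 | step 8 | (2R,5Z)-7-hydroxy-2-[(4S,5E)-4-(hydroxymethyl)-7-(2-oxo-2,5-dihydrofuran-3-yl)hept-5-en-1-yl]-6-methylhept-5-en-1-yl acetate | CC(=O)OC[C@@H](CC/C=C(/C)CO)CCC[C@H](CO)/C=C/CC1=CCOC1=O
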